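**Plan**

- Cuts, in retrosynthetic order: the O‑protecting groups; upper C3–OH and C4–H (hydroboration of a flav‑3‑ene); upper O1–C2, which opens ring C (the strategic cut); upper C4–lower C6 (aryl‑metal plus ketone); the lower unit goes back to the same chalcone.
- Forward: gallacetophenone → chalcone 4 → lower 2H‑chromene → all‑cis flavan‑3,4‑diol → 6‑bromide; its aryl‑cerium adds to a second portion of chalcone 4; acid closes ring C; hydroboration; deprotection.
- Enabling feature: upper C4 is benzylic to ring A (free O1–H ortho to it) and to ring D and allylic to C2=C3, and C2 is benzylic to ring B with a para oxygen. Loss of water therefore gives a C2–C3–C4 allyl cation that is the o‑quinone methide of ring A, and O1 can reach C2 in a six‑membered closure.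
- Stereochemistry: upper C2 from a chiral phosphoramide counter‑anion; upper C3 and C4 from one syn hydroboration anti to the 2‑aryl group; lower C2 from the same catalysis with the antipodal acid; lower C3 and C4 from two hydride reductions anti to the 2‑aryl group.

Key step: step 14

Remark on naming: flavan numbering is used. The upper unit is the 4‑aryl‑flavan‑3‑ol (benzo ring A, 2‑aryl ring B, pyran ring C); the lower unit is the flavan‑3,4‑diol (benzo ring D, 2‑aryl ring E, pyran ring F). α means the face of the 2‑aryl group of the lower unit.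

Remark on the catalyst: the route is written for the phosphoramide enantiomer that gives 7 in step 4 and the one that gives 22 in step 14. The first run shows the sense of induction.

**Step 1**
Reactants: 1 1‑(2,3,4‑trihydroxyphenyl)ethanone
Product: 2 1‑[3,4‑bis(benzyloxy)‑2‑hydroxyphenyl]ethanone
Conditions: BnBr (2.1 equiv), K2CO3, acetone, reflux
Reagents that add atoms: benzyl bromide BrCc1ccccc1
Why: Williamson etherification; the 2‑hydroxyl is hydrogen‑bonded to the ketone and is the least reactive, so the 3‑ and 4‑hydroxyls should be alkylated selectively.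

**Step 2**
Reactants: 2 1‑[3,4‑bis(benzyloxy)‑2‑hydroxyphenyl]ethanone; 3 4‑(benzyloxy)benzaldehyde
Product: 4 (E)‑1‑[3,4‑bis(benzyloxy)‑2‑hydroxyphenyl]‑3‑[4‑(benzyloxy)phenyl]prop‑2‑en‑1‑one
Conditions: KOH (aq), EtOH, rt
Reagents that add atoms: none
Why: Claisen–Schmidt condensation of a methyl ketone with a non‑enolisable aldehyde, which should give the E‑chalcone under thermodynamic control.

**Step 3**
Reactants: 4 chalcone
Product: 5 (E)‑1‑[3,4‑bis(benzyloxy)‑2‑hydroxyphenyl]‑3‑[4‑(benzyloxy)phenyl]prop‑2‑en‑1‑ol (racemic)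
Conditions: i‑Bu2AlH (2.5 equiv), THF/toluene, −78 °C; aq potassium sodium tartrate; used crude
Reagents that add atoms: none
Why: 1,2‑reduction of the enone by the aluminium hydride (the first equivalent is spent on the phenol); the carbinol is racemic, which is of no consequence because this centre is lost in step 4, and the basic work‑up should keep the labile alcohol from ionising.

**Step 4**
Reactants: 5 allylic alcohol
Product: 7 (2S)‑7,8‑bis(benzyloxy)‑2‑[4‑(benzyloxy)phenyl]‑2H‑chromene, via o‑quinone methide 6 (not isolated)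
Conditions: 3,3'‑bis(2,4,6‑triisopropylphenyl)‑H8‑BINOL N‑triflylphosphoramide (5 mol %) of the handedness that delivers (2S)‑7, toluene, 4 Å sieves, −78 °C, dark
Reagents that add atoms: none
Why: chiral Brønsted acid catalysed intramolecular allylic substitution, the same reaction type as the key step run with the antipodal acid: ionisation to the allyl cation (protonated 6) and closure of the phenol oxygen on the benzylic terminus inside a chiral contact ion pair, the phosphoramide anion setting C2.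

**Step 5**
Reactants: 7 (2S)‑2H‑chromene
Product: 9 (2R,3S)‑7,8‑bis(benzyloxy)‑2‑[4‑(benzyloxy)phenyl]chroman‑3‑ol, via 3‑borylflavan 8 (not isolated)
Conditions: BH3·THF, THF, 0 °C → rt; then NaOH (aq), H2O2, 0 °C
Reagents that add atoms: hydrogen peroxide OO
Why: hydroboration–oxidation of the styrene‑type double bond; boron should go to the non‑benzylic C3 on the face anti to the 2‑aryl group, so the hydroxyl comes out 2,3‑trans after oxidation with retention.

**Step 6**
Reactants: 9 2,3‑trans‑flavan‑3‑ol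
Product: 10 (2R)‑7,8‑bis(benzyloxy)‑2‑[4‑(benzyloxy)phenyl]chroman‑3‑one
Conditions: Dess–Martin periodinane, NaHCO3, CH2Cl2, 0 °C → rt; used at once
Reagents that add atoms: none
Why: Dess–Martin oxidation under buffered, non‑enolising conditions, which should leave the labile C2 centre next to the new ketone untouched.

**Step 7**
Reactants: 10 flavan‑3‑one
Product: 11 (2R,3R)‑7,8‑bis(benzyloxy)‑2‑[4‑(benzyloxy)phenyl]chroman‑3‑ol
Conditions: LiBH(s‑Bu)3 (L‑Selectride), LiBr, THF, −78 °C; then H2O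
Reagents that add atoms: none
Why: the bulky hydride should attack the ketone from the face opposite to the 2‑aryl group, which gives the 2,3‑cis alcohol (oxidation–reduction inversion of C3).

**Step 8**
Reactants: 11 2,3‑cis‑flavan‑3‑ol
Product: 12 (2R,3R,4S)‑7,8‑bis(benzyloxy)‑2‑[4‑(benzyloxy)phenyl]chromane‑3,4‑diol
Conditions: DDQ (2 equiv), CH2Cl2/H2O, rt
Reagents that add atoms: water O
Why: oxidative benzylic C–H functionalisation; DDQ should abstract hydride from C4, the benzylic position of the most electron‑rich ring (ring D, para to the 7‑benzyloxy group), and water traps the cation anti to the axial 3‑hydroxyl; the C4 configuration is erased in step 9.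

**Step 9**
Reactants: 12 2,3‑cis‑3,4‑trans‑diol
Product: 13 (2R,3S)‑7,8‑bis(benzyloxy)‑2‑[4‑(benzyloxy)phenyl]‑3‑hydroxychroman‑4‑one
Conditions: MnO2 (activated, excess), CH2Cl2, rt
Reagents that add atoms: none
Why: MnO2 oxidises the benzylic C4 alcohol selectively over the aliphatic 3‑hydroxyl, under neutral conditions that should not epimerise the 2,3‑cis hydroxy ketone.

**Step 10**
Reactants: 13 2,3‑cis‑3‑hydroxyflavan‑4‑one
Product: 14 (2R,3R,4R)‑7,8‑bis(benzyloxy)‑2‑[4‑(benzyloxy)phenyl]chromane‑3,4‑diol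
Conditions: NaBH4, EtOH/THF, −20 °C
Reagents that add atoms: none
Why: hydride reduction of the ketone from the face anti to the axial 3‑hydroxyl and the 2‑aryl group should give the 3,4‑cis alcohol, hence the all‑cis diol; the low temperature keeps C3 from epimerising.

**Step 11**
Reactants: 14 all‑cis diol
Product: 15 all‑cis 7,8‑bis(benzyloxy)‑2‑[4‑(benzyloxy)phenyl]‑3,4‑bis(tert‑butyldimethylsilyloxy)chromane
Conditions: TBSOTf (2.5 equiv), 2,6‑lutidine, CH2Cl2, 0 °C → rt
Reagents that add atoms: tert‑butyldimethylsilyl trifluoromethanesulfonate CC(C)(C)[Si](C)(C)OS(=O)(=O)C(F)(F)F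
Why: silyl triflate with a hindered base silylates both secondary hydroxyls, which makes the unit inert to organolithium, acid catalyst and borane and removable later by fluoride without acid.

**Step 12**
Reactants: 15 bis‑silyl ether
Product: 16 6‑bromo derivative of 15
Conditions: NBS (1.05 equiv), CH2Cl2, −20 → 0 °C
Reagents that add atoms: N‑bromosuccinimide O=C1CCC(=O)N1Br
Why: electrophilic aromatic bromination should go to C6, which is para to the pyran oxygen and ortho to the 7‑benzyloxy group, whereas C5 is activated only by the twisted 8‑benzyloxy group and ring E by a single ether.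

**Step 13**
Reactants: 16 aryl bromide; 4 chalcone
Product: 20 1‑[3,4‑bis(benzyloxy)‑2‑hydroxyphenyl]‑3‑[4‑(benzyloxy)phenyl]‑1‑(C6 of flavan 15)prop‑2(E)‑en‑1‑ol (both carbinol epimers), via aryllithium 17 (not isolated), via arylcerium dichloride 18 (not isolated), via chalcone sodium phenoxide 19 (not isolated)
Conditions: 16, t‑BuLi (2.0 equiv), THF, −78 °C; CeCl3 (anhydrous), −78 °C; then 4 pre‑treated with NaH (THF, 0 °C), −78 → −30 °C; aq NaH2PO4/Na2HPO4 buffer (pH 7); filtration through Et3N‑deactivated silica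
Reagents that add atoms: none
Why: bromine–lithium exchange, transmetalation to the weakly basic, carbonyl‑selective organocerium reagent and 1,2‑addition to the ketone of the chalcone, whose phenol is masked as its sodium salt; the new carbinol centre is formed as a mixture, which is of no consequence because it is ionised in step 14.

**Step 14**
Reactants: 20 tertiary allylic carbinol
Product: 22 7,8‑bis(benzyloxy)‑2‑[4‑(benzyloxy)phenyl]‑2H‑chromene with (2R) configuration joined through C4 to C6 of flavan 15, via o‑quinone methide 21 (not isolated)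
Conditions: 3,3'‑bis(2,4,6‑triisopropylphenyl)‑H8‑BINOL N‑triflylphosphoramide (5–10 mol %) of the handedness that delivers the (2R)‑chromene 22, toluene, 4 Å sieves, −78 °C, dark
Reagents that add atoms: none
Why: The strong chiral acid ionises the tertiary carbinol, which is benzylic to rings A and D and allylic to C2=C3, to a 1,3‑diarylallyl cation that is at the same time the protonated vinyl o‑quinone methide 21 of ring A, is stabilised at C2 by the para‑benzyloxy group of ring B, and stays paired with the chiral phosphoramide anion. The free phenol oxygen O1 then adds to the allyl terminus C2, so ring C closes in a 6‑endo‑trig allylic substitution (equivalently an oxa‑6π electrocyclisation of the o‑quinone methide) and the double bond ends at C3=C4 in conjugation with rings A and D. The closest known reaction type is the N‑triflylphosphoramide‑catalysed asymmetric allylic substitution of 2‑(1‑hydroxyallyl)phenols to 2,4‑disubstituted 2H‑chromenes through contact ion pairs. The only new stereocentre, C2, is set by the counter‑anion, which is hydrogen‑bonded to the phenol and shields one face of the planar cation, so both carbinol epimers of 20 converge and the remote centres of the lower unit should have little say. The step needs enantioface selectivity at C2, closure through O1, and ionisation of this carbinol in preference to the benzylic C4–OTBS of ring F; these rest on the tight ion pair in toluene at −78 °C, on O1 being the only nucleophile that can reach C2 in a six‑membered transition state, and on the far greater stability of the doubly benzylic, allylic, o‑hydroxy‑substituted cation.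

**Step 15**
Reactants: 22 4‑aryl‑2H‑chromene
Product: 24 the target with all six phenols benzylated and the lower 3,4‑diol as its bis‑TBS ether, via 3‑borylflavan 23 (not isolated)
Conditions: BH3·THF (excess), THF, 0 °C → rt; then NaOH (aq), H2O2, 0 °C
Reagents that add atoms: hydrogen peroxide OO
Why: hydroboration–oxidation of the trisubstituted C3=C4 bond; boron should go to the less substituted C3 and hydrogen to the diaryl‑substituted C4, both from the face anti to the 2‑aryl group, so one syn addition sets the 3‑hydroxyl trans to ring B and ring D at C4 trans to the 3‑hydroxyl (2,3‑trans‑3,4‑trans).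

**Step 16**
Reactants: 24 protected dimer
Product: 25 hexa‑O‑benzyl ether of the target (all six phenols benzylated)
Conditions: n‑Bu4NF, THF, rt → 40 °C
Reagents that add atoms: none
Why: fluoride‑mediated cleavage of both silyl ethers; no phenol is free at this stage, so no phenoxide chemistry can intervene.

**Step 17**
Reactants: 25 hexa‑O‑benzyl ether
Product: 26 (2R,3R,4R)‑6‑[(2S,3R,4S)‑3,7,8‑trihydroxy‑2‑(4‑hydroxyphenyl)chroman‑4‑yl]‑2‑(4‑hydroxyphenyl)chromane‑3,4,7,8‑tetrol
Conditions: H2 (1 atm), Pd(OH)2/C, THF/MeOH, rt, stopped at complete debenzylation; filtration under argon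
Reagents that add atoms: none
Why: hydrogenolysis of six aryl benzyl ethers in neutral medium; these should cleave much faster than the benzylic C4–OH of ring F and the two benzylic C2–O1 bonds, which generally survive neutral hydrogenolysis.

**Compound list**

1 | 1‑(2,3,4‑trihydroxyphenyl)ethanone (gallacetophenone) | CC(=O)c1ccc(O)c(O)c1O | starting material
2 | 1‑[3,4‑bis(benzyloxy)‑2‑hydroxyphenyl]ethanone | CC(=O)c1ccc(OCc2ccccc2)c(OCc2ccccc2)c1O | intermediate
3 | 4‑(benzyloxy)benzaldehyde | O=Cc1ccc(OCc2ccccc2)cc1 | starting material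
4 | (E)‑1‑[3,4‑bis(benzyloxy)‑2‑hydroxyphenyl]‑3‑[4‑(benzyloxy)phenyl]prop‑2‑en‑1‑one | O=C(/C=C/c1ccc(OCc2ccccc2)cc1)c1ccc(OCc2ccccc2)c(OCc2ccccc2)c1O | intermediate
5 | (E)‑1‑[3,4‑bis(benzyloxy)‑2‑hydroxyphenyl]‑3‑[4‑(benzyloxy)phenyl]prop‑2‑en‑1‑ol, racemic | OC(/C=C/c1ccc(OCc2ccccc2)cc1)c1ccc(OCc2ccccc2)c(OCc2ccccc2)c1O | intermediate
6 | o‑quinone methide from 5 (formed in the flask): 2,3‑bis(benzyloxy)‑6‑{(E)‑3‑[4‑(benzyloxy)phenyl]allylidene}cyclohexa‑2,4‑dien‑1‑one | O=C1C(OCc2ccccc2)=C(OCc2ccccc2)C=CC1=C/C=C/c1ccc(OCc2ccccc2)cc1 | intermediate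
7 | (2S)‑7,8‑bis(benzyloxy)‑2‑[4‑(benzyloxy)phenyl]‑2H‑chromene | c1ccccc1COc1ccc(cc1)[C@H]1Oc2c(ccc(OCc3ccccc3)c2OCc2ccccc2)C=C1 | intermediate
8 | 2,3‑trans‑3‑borylflavan from 7 (formed in the flask) | c1ccccc1COc1ccc(cc1)[C@H]1Oc2c(ccc(OCc3ccccc3)c2OCc2ccccc2)C[C@@H]1B | intermediate
9 | (2R,3S)‑7,8‑bis(benzyloxy)‑2‑[4‑(benzyloxy)phenyl]chroman‑3‑ol (2,3‑trans) | c1ccccc1COc1ccc(cc1)[C@H]1Oc2c(ccc(OCc3ccccc3)c2OCc2ccccc2)C[C@@H]1O | intermediate
10 | (2R)‑7,8‑bis(benzyloxy)‑2‑[4‑(benzyloxy)phenyl]chroman‑3‑one | c1ccccc1COc1ccc(cc1)[C@H]1Oc2c(ccc(OCc3ccccc3)c2OCc2ccccc2)CC1=O | intermediate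
11 | (2R,3R)‑7,8‑bis(benzyloxy)‑2‑[4‑(benzyloxy)phenyl]chroman‑3‑ol (2,3‑cis) | c1ccccc1COc1ccc(cc1)[C@H]1Oc2c(ccc(OCc3ccccc3)c2OCc2ccccc2)C[C@H]1O | intermediate
12 | (2R,3R,4S)‑7,8‑bis(benzyloxy)‑2‑[4‑(benzyloxy)phenyl]chromane‑3,4‑diol (2,3‑cis‑3,4‑trans) | c1ccccc1COc1ccc(cc1)[C@H]1Oc2c(ccc(OCc3ccccc3)c2OCc2ccccc2)[C@H](O)[C@H]1O | intermediate
13 | (2R,3S)‑7,8‑bis(benzyloxy)‑2‑[4‑(benzyloxy)phenyl]‑3‑hydroxychroman‑4‑one (2,3‑cis) | c1ccccc1COc1ccc(cc1)[C@H]1Oc2c(ccc(OCc3ccccc3)c2OCc2ccccc2)C(=O)[C@H]1O | intermediate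
14 | (2R,3R,4R)‑7,8‑bis(benzyloxy)‑2‑[4‑(benzyloxy)phenyl]chromane‑3,4‑diol (all‑cis) | c1ccccc1COc1ccc(cc1)[C@H]1Oc2c(ccc(OCc3ccccc3)c2OCc2ccccc2)[C@@H](O)[C@H]1O | intermediate
15 | bis‑TBS ether of 14 (all‑cis) | c1ccccc1COc1ccc(cc1)[C@H]1Oc2c(ccc(OCc3ccccc3)c2OCc2ccccc2)[C@@H](O[Si](C)(C)C(C)(C)C)[C@H]1O[Si](C)(C)C(C)(C)C | intermediate
16 | 6‑bromo derivative of 15 | c1ccccc1COc1ccc(cc1)[C@H]1Oc2c(cc(Br)c(OCc3ccccc3)c2OCc2ccccc2)[C@@H](O[Si](C)(C)C(C)(C)C)[C@H]1O[Si](C)(C)C(C)(C)C | intermediate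
17 | 6‑lithio derivative of 15 (formed in the flask) | c1ccccc1COc1ccc(cc1)[C@H]1Oc2c(cc([Li])c(OCc3ccccc3)c2OCc2ccccc2)[C@@H](O[Si](C)(C)C(C)(C)C)[C@H]1O[Si](C)(C)C(C)(C)C | intermediate
18 | 6‑(dichlorocerio) derivative of 15 (formed in the flask) | c1ccccc1COc1ccc(cc1)[C@H]1Oc2c(cc([Ce](Cl)Cl)c(OCc3ccccc3)c2OCc2ccccc2)[C@@H](O[Si](C)(C)C(C)(C)C)[C@H]1O[Si](C)(C)C(C)(C)C | intermediate
19 | sodium phenoxide of chalcone 4 (formed in the flask) | [Na+].[O-]c1c(OCc2ccccc2)c(OCc2ccccc2)ccc1C(=O)/C=C/c1ccc(OCc2ccccc2)cc1 | intermediate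
20 | tertiary allylic carbinol: C6 of 15 bonded to C(OH)[3,4‑bis(benzyloxy)‑2‑hydroxyphenyl][(E)‑4‑(benzyloxy)styryl], both carbinol epimers | c1ccccc1COc1ccc(cc1)[C@H]1Oc2c(cc(C(O)(/C=C/c3ccc(OCc4ccccc4)cc3)c3ccc(OCc4ccccc4)c(OCc4ccccc4)c3O)c(OCc3ccccc3)c2OCc2ccccc2)[C@@H](O[Si](C)(C)C(C)(C)C)[C@H]1O[Si](C)(C)C(C)(C)C | intermediate
21 | o‑quinone methide from 20 (formed in the flask) | c1ccccc1COc1ccc(cc1)[C@H]1Oc2c(cc(C(/C=C/c3ccc(OCc4ccccc4)cc3)=C3C=CC(OCc4ccccc4)=C(OCc4ccccc4)C3=O)c(OCc3ccccc3)c2OCc2ccccc2)[C@@H](O[Si](C)(C)C(C)(C)C)[C@H]1O[Si](C)(C)C(C)(C)C | intermediate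
22 | upper (2R)‑2‑[4‑(benzyloxy)phenyl]‑7,8‑bis(benzyloxy)‑2H‑chromen‑4‑yl unit on C6 of 15 | c1ccccc1COc1ccc(cc1)[C@H]1Oc2c(cc(C3=C[C@H](c4ccc(OCc5ccccc5)cc4)Oc4c(OCc5ccccc5)c(OCc5ccccc5)ccc43)c(OCc3ccccc3)c2OCc2ccccc2)[C@@H](O[Si](C)(C)C(C)(C)C)[C@H]1O[Si](C)(C)C(C)(C)C | intermediate
23 | upper 2,3‑trans‑3,4‑trans‑3‑boryl‑4‑arylflavan from 22 (formed in the flask) | c1ccccc1COc1ccc(cc1)[C@H]1Oc2c(cc([C@H]3c4ccc(OCc5ccccc5)c(OCc5ccccc5)c4O[C@@H](c4ccc(OCc5ccccc5)cc4)[C@@H]3B)c(OCc3ccccc3)c2OCc2ccccc2)[C@@H](O[Si](C)(C)C(C)(C)C)[C@H]1O[Si](C)(C)C(C)(C)C | intermediate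
24 | hexa‑O‑benzyl (phenols), lower 3,4‑bis‑O‑TBS ether of the target | c1ccccc1COc1ccc(cc1)[C@H]1Oc2c(cc([C@H]3c4ccc(OCc5ccccc5)c(OCc5ccccc5)c4O[C@@H](c4ccc(OCc5ccccc5)cc4)[C@@H]3O)c(OCc3ccccc3)c2OCc2ccccc2)[C@@H](O[Si](C)(C)C(C)(C)C)[C@H]1O[Si](C)(C)C(C)(C)C | intermediate
25 | hexa‑O‑benzyl (phenols) ether of the target | c1ccccc1COc1ccc(cc1)[C@H]1Oc2c(cc([C@H]3c4ccc(OCc5ccccc5)c(OCc5ccccc5)c4O[C@@H](c4ccc(OCc5ccccc5)cc4)[C@@H]3O)c(OCc3ccccc3)c2OCc2ccccc2)[C@@H](O)[C@H]1O | intermediate
26 | (2R,3R,4R)‑6‑[(2S,3R,4S)‑3,7,8‑trihydroxy‑2‑(4‑hydroxyphenyl)chroman‑4‑yl]‑2‑(4‑hydroxyphenyl)chromane‑3,4,7,8‑tetrol | Oc1ccc([C@H]2Oc3c(cc([C@H]4c5ccc(O)c(O)c5O[C@@H](c5ccc(O)cc5)[C@@H]4O)c(O)c3O)[C@@H](O)[C@H]2O)cc1 | target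

**Step count**

Total steps: 17. Longest linear sequence: 17 (1 → 26; chalcone 4 enters a second time in step 13).

**Steps most likely to fail**

Step 14. The risk is loss of enantiocontrol: carbinol 20 ionises so easily that racemic background cyclisation can occur on work‑up, on silica or through traces of achiral acid, and the strongly stabilised cation may form a loose ion pair next to the bulky chiral ring D substituent. The fallback sets C2 before the diaryl carbinol exists. It sets out from 2 and 16 and returns at 22. Acetophenone 2 is condensed with DMF dimethyl acetal to the enaminone (E)‑1‑[3,4‑bis(benzyloxy)‑2‑hydroxyphenyl]‑3‑(dimethylamino)prop‑2‑en‑1‑one F1, which is closed with acid to 7,8‑bis(benzyloxy)chromone F2. Asymmetric 1,4‑addition of 4‑(benzyloxy)phenylboronic acid ([Rh(OH)(cod)]2 with the chiral bisphosphine enantiomer that gives the R product) should give (2R)‑7,8‑bis(benzyloxy)‑2‑[4‑(benzyloxy)phenyl]chroman‑4‑one F3. The organocerium 18 made from 16 adds to its ketone to give the tertiary 4‑arylflavan‑4‑ol F4, and dehydration with Burgess reagent gives 22.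

Step 4. The risk is poor enantioface discrimination with the less substituted secondary cation, together with racemic cyclisation of the very labile alcohol 5 before it meets the catalyst. The fallback sets out from 2 and returns at 7. Chromone F2, made from 2 as above, undergoes the same asymmetric 1,4‑addition with the antipodal ligand to give (2S)‑7,8‑bis(benzyloxy)‑2‑[4‑(benzyloxy)phenyl]chroman‑4‑one F5. NaBH4 reduces it to the 2,4‑cis alcohol (2S,4S)‑7,8‑bis(benzyloxy)‑2‑[4‑(benzyloxy)phenyl]chroman‑4‑ol F6, and dehydration with Burgess reagent gives 7.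

Step 13. The risk is competing conjugate addition and incomplete carbonyl addition: the phenoxide turns the ketone into a vinylogous carboxylate and the carbonyl is flanked by two ortho‑substituted aryl groups. The fallback masks the phenol as a neutral silyl ether. It sets out from 4 and 16 and returns at 20. Chalcone 4 is silylated (TBSCl, imidazole, DMF) to its O‑TBS ether F7. Aryllithium 17, made from 16, adds to the now more electrophilic ketone at −78 °C to give the carbinol aryl silyl ether F8 (or its O‑to‑O silyl‑migrated isomer). n‑Bu4NF buffered with AcOH at 0 °C then frees the phenol to give 20.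

**Further compounds**

F1 | step 14 | (E)‑1‑[3,4‑bis(benzyloxy)‑2‑hydroxyphenyl]‑3‑(dimethylamino)prop‑2‑en‑1‑one | CN(C)/C=C/C(=O)c1ccc(OCc2ccccc2)c(OCc2ccccc2)c1O
F2 | step 14 | 7,8‑bis(benzyloxy)‑4H‑chromen‑4‑one | O=c1ccoc2c1ccc(OCc1ccccc1)c2OCc1ccccc1
F3 | step 14 | (2R)‑7,8‑bis(benzyloxy)‑2‑[4‑(benzyloxy)phenyl]chroman‑4‑one | O=C1C[C@H](c2ccc(OCc3ccccc3)cc2)Oc2c1ccc(OCc1ccccc1)c2OCc1ccccc1
F4 | step 14 | tertiary flavan‑4‑ol: C4 of F3 bearing OH and C6 of flavan 15 | c1ccccc1COc1ccc(cc1)[C@H]1Oc2c(cc(C3(O)C[C@H](c4ccc(OCc5ccccc5)cc4)Oc4c(OCc5ccccc5)c(OCc5ccccc5)ccc43)c(OCc3ccccc3)c2OCc2ccccc2)[C@@H](O[Si](C)(C)C(C)(C)C)[C@H]1O[Si](C)(C)C(C)(C)C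
F5 | step 4 | (2S)‑7,8‑bis(benzyloxy)‑2‑[4‑(benzyloxy)phenyl]chroman‑4‑one | c1ccccc1COc1ccc(cc1)[C@H]1Oc2c(ccc(OCc3ccccc3)c2OCc2ccccc2)C(=O)C1
F6 | step 4 | (2S,4S)‑7,8‑bis(benzyloxy)‑2‑[4‑(benzyloxy)phenyl]chroman‑4‑ol | c1ccccc1COc1ccc(cc1)[C@H]1Oc2c(ccc(OCc3ccccc3)c2OCc2ccccc2)[C@@H](O)C1
F7 | step 13 | O‑TBS ether of chalcone 4 | O=C(/C=C/c1ccc(OCc2ccccc2)cc1)c1ccc(OCc2ccccc2)c(OCc2ccccc2)c1O[Si](C)(C)C(C)(C)C
F8 | step 13 | aryl O‑TBS ether of carbinol 20 | c1ccccc1COc1ccc(cc1)[C@H]1Oc2c(cc(C(O)(/C=C/c3ccc(OCc4ccccc4)cc3)c3ccc(OCc4ccccc4)c(OCc4ccccc4)c3O[Si](C)(C)C(C)(C)C)c(OCc3ccccc3)c2OCc2ccccc2)[C@@H](O[Si](C)(C)C(C)(C)C)[C@H]1O[Si](C)(C)C(C)(C)C
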